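## Structural features

The target is a trans-2-aryl-3-(hydroxymethyl)-2,3-dihydrobenzofuran. Benzo ring A is fused through C3a and C7a to the dihydrofuran ring (O1, C2, C3); C2 carries a 3,4,5-trimethoxyphenyl ring (ring C); C5, para to O1, carries an (E)-3-hydroxyprop-1-enyl chain. The two stereocentres, C2 (R) and C3 (S), are neighbours and their substituents are trans. C2 is a benzylic ether carbon between an electron-rich arene and a phenolic oxygen, so it can ionise in acid and is open to hydrogenolysis. The cinnamyl-type allylic alcohol is sensitive to acid, hydrogenation and oxidation, whereas the three methoxy groups are spectators. The real difficulty is twofold: to fix C2 and C3 in absolute and relative terms, and to place O1 and C3 on adjacent carbons of ring A with the chain para to oxygen and hydrogen at C4, C6 and C7. The key step uses this ortho pattern: O1 on C7a and C3 on C3a are the two bonds an aryne forms when it takes up an oxygen nucleophile and then a carbon electrophile. Because that electrophile is an enoate tethered to the oxygen, C3 emerges with a two-carbon ester arm that must later be cut back to CH2OH, C4 needs a removable control substituent, and C5 a masked form of the chain.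

## Logic of the disconnections

**26 ⇒ 25 ⇒ 23 + 24.** The allylic C–OH of 26 is taken back to the ester level (25), and the C=C bond between the ring A-bound carbon and its neighbour is then cut to give 23 and the two-carbon unit 24. The cut is made there because the allylic alcohol is the most fragile part of 26 and should be made last from a robust carbonyl group. The gain is that the side chain shrinks to one carbon on C5. The forward steps must give the E alkene only and must reduce the ester without harming the free hydroxymethyl group or C2.

**23 ⇒ 21.** No skeletal bond is cut; the formyl carbon of 23 is the nitrile carbon of 21. A nitrile survives all the earlier chemistry at the C3 arm and is wanted as an electron-withdrawing group para to O1 in the ring-forming step. The forward step must be a partial reduction that stops at the imine stage beside a free hydroxyl group.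

**21 ⇒ 18 ⇒ 17.** In the reverse sense a carboxyl carbon is added to the hydroxymethyl carbon: the C–O bond on the C3 arm of 21 becomes the CH2–CO2H bond of 18, the acid of 17. The reason is that a C3–CH2–C(=O) arm is what conjugate addition to an enoate leaves, so C3 can be made by C–C bond formation. The cost is one extra carbon. The forward step must excise it with C–O bond formation through a primary radical beside C3, which has to be trapped before the C2–C3 bond can fragment, and it is placed before any alkene exists because thiyl radicals take part.

**17 ⇒ 16.** The C4–H bond of 17 is replaced by C4–Cl. The chlorine is only a control element for the ring-forming step and is removed right afterwards, while the neighbouring nitrile still activates the C–Cl bond. The forward hydrodechlorination must spare the nitrile, the ester and the benzylic C2–O1 bond.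

**16 ⇒ 5 + 12 (through 13, 14 and 15).** O1–C7a and C3–C3a are cut together and the dihydrofuran ring opens. They belong together because they sit on adjacent carbons of ring A, as after an aryne has taken up a nucleophile (the oxygen of 5) and an electrophile (its enoate beta-carbon). This is the largest simplification of the route: 16 falls into two fragments of similar size, the C2 centre is delegated to 5, and ring A becomes a simple benzene derivative. The forward step must put oxygen on the aryne carbon remote from chlorine, close the five-membered ring before the carbanion is quenched, and place the C3 arm trans to the C2 aryl group.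

**12 ⇒ 10 ⇒ 7 ⇒ 6.** The O–S bond, the C–Si bond and the carbamate O–C bond are cut in turn. Silicon is needed on the carbon between oxygen and chlorine, the most acidic ring position of 7, so a carbamate-directed metalation is the natural entry, and the carbamate can be exchanged for triflate in one flask. 6 already carries every ring substituent. The base must remove that proton without attacking the nitrile, and the aryl anion must be silylated before it loses chloride.

**5 ⇒ 4 ⇒ 1 + 2.** The E alkene of 5 is taken back to the alkyne of 4, and the bond between the carbinol carbon and the alkyne is cut to give 1 and 2. Enantioselective alkynylation of an aromatic aldehyde is a dependable source of a single propargylic alcohol enantiomer, and its hydroxyl group then directs a trans reduction. Both components are simple. The forward steps must set the carbinol centre with high enantioselectivity, give the E geometry (a Z enoate would lactonise) and avoid racemising the doubly activated carbinol.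

## Other disconnections considered

**Alternative 1:** The cut removes the three ring A bonds C3a–C7a, C4–C5 and C6–C7, so that ring A unravels into triyne A2, which holds an ethynyl ether, a silylalkyne and a propargyl alkyne in one chain.
- Forward key step: RhCl(PPh3)3 would cyclotrimerise A2 intramolecularly to A1, closing ring A, the dihydrofuran ring and a temporary oxasilole ring at once.
- In its favour: the tethers dictate the substitution pattern of ring A, so there is no regiochemical question and no blocking group. C3 already has its CH2O carbon and C5 arrives as a benzylic CH2–O, so no carbon is excised. Silicon at C4 leaves by protodesilylation.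
- Against it here: both stereocentres must be built in an open chain beforehand by a separate stereocontrolled sequence. The ethynyl ether of a secondary, electron-rich benzylic alcohol is laborious to make and prone to hydration and thermal retro-ene fragmentation. A2 is assembled linearly. After the key step the oxasilole must be opened, C4 desilylated, the C5 carbinol oxidised, the chain extended and reduced, and the silyl ether removed.
- Comparison: on structure the alternative is the better plan in atom bookkeeping (no chlorine to remove, no carbon to excise) and equal in leaving the olefination to the end. On mechanism it rests on an established catalytic reaction class, which is better than the unprecedented step chosen here, although the ynol ether adds its own uncertainty. On step economy the chosen plan should be shorter, because 5 and 12 are made in two and three steps and joined convergently.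

**Alternative 2:** The cut is C3–C3a, traced back through a 1,2-shift of the ring A carbon (future C3a) to the ketone carbon of flavanone A4.
- Forward key step: PhI(OAc)2 in acidic trimethyl orthoformate turns the ketone into its enol ether, trivalent iodine adds at C3, and the ring A carbon migrates from the former carbonyl carbon to C3 as iodine departs in its monovalent state. The pyranone contracts to the dihydrofuran ring and the former carbonyl carbon becomes the ester carbon of A3.
- In its favour: this is an established reaction type for flavanones. The trans isomer is favoured thermodynamically because C3 is epimerisable. The C3 substituent already has the right carbon count (ester to CH2OH in one reduction). Bromine at C5 lets the chain be attached by one palladium-catalysed coupling.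
- Against it here: the C2 centre of A4 stands beta to the ketone and is lost whenever the pyranone ring opens by retro-oxa-Michael reaction, which acid promotes. Enantiopurity would therefore have to be created by an asymmetric conjugate arylation or oxa-Michael closure and then carried through an acidic oxidation. Electron-rich ring C can compete as the migrating group (shift from C2 to C3) or be attacked by the oxidant. In A3 the C2–O1 bond is beta to the ester carbonyl, so base can open the ring.
- Comparison: on step economy the alternative is better (no carbon excision, no dechlorination, no nitrile-to-chain sequence). On mechanism it is better precedented. On structure the two are equal in delivering the trans arrangement. The chosen plan is stronger only in the security of the absolute configuration, since the C–O bond of the carbinol in 5 is never broken and no acid is used up to 16.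

**Alternative 3:** The cut is O1–C2, giving diol A6, in which the benzylic carbinol may have either configuration.
- Forward key step: BF3·OEt2 ionises the benzylic alcohol and the ring A phenol captures the cation, closing the dihydrofuran ring to A5. Both carbinol epimers pass through the same cation, and the C3 centre steers ring C to the trans position.
- In its favour: only the C3 centre has to be made deliberately, for instance by an auxiliary-controlled enolate reaction. The hydroxymethyl group is in place. Bromine at C5 accepts the chain by a Heck-type coupling. The route is short.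
- Against it here: the cation is generated next to the only controlled stereocentre, so proton loss towards a stilbene-type alkene or a 1,2-hydride shift would erase it. The 3,4,5-trimethoxyphenyl group stabilises the cation less than a 4-oxygenated phenyl ring with free ortho positions, so ionisation needs more forcing acid. The free primary alcohol may need protection. The trans preference rests on a modest energy difference.
- Comparison: on step economy and on precedent this alternative is the better plan. On structure it is equal (same trans outcome), and its indifference to the carbinol configuration is an advantage the chosen plan lacks. The chosen plan is ahead only in closing the ring under basic fluoride conditions that cannot ionise C2 and in making two ring bonds in one operation from two simple fragments.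

Key step: step 6

## Remarks before the steps

- Numbering O1, C2, C3, C3a, C4–C7, C7a of the dihydrobenzofuran is used throughout.
- Assumption: (R,R)-ProPhenol is taken to deliver the alkynyl group to the Re face of 1; if the sense is the opposite, the (S,S)-ligand is used and nothing else changes.
- The constitutions and configurations of 5, 12 and 16 were checked atom by atom against the target and need no correction. Descriptors change without any change in spatial arrangement: 4 is S while 5 is R (alkynyl outranks aryl, alkenyl does not), and C3 is R in 15–19 and S from 20 onwards (CH2O outranks C3a, CH2C does not).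
- Design changes concern how the precursors are made and used. The silylation uses a lithium amide and not an alkyllithium, because of the nitrile. Alkoxide 13 is kept in excess and 12 is added slowly, so that enolate 15 does not meet free aryne. Chlorine is removed while the nitrile still activates it.

## Route

Step 1
Reactants: 1 3,4,5-trimethoxybenzaldehyde; 2 methyl propiolate
Product: 4 methyl (S)-4-hydroxy-4-(3,4,5-trimethoxyphenyl)but-2-ynoate, via methylzinc acetylide 3 (not isolated)
Conditions: ZnMe2 (3 equiv), (R,R)-ProPhenol (10 mol%), Ph3P=O (20 mol%), PhMe, 0 °C; aq NH4Cl
Reagents that add atoms: none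
Why: Zinc-mediated catalytic asymmetric alkynylation of an aldehyde: ZnMe2 metalates 2 to acetylide 3, which the dinuclear zinc–ProPhenol complex should deliver to the Re face of 1, setting the carbinol centre as S. The zinc acetylide is non-basic and soft enough to leave the ester alone.

Step 2
Reactants: 4 methyl (S)-4-hydroxy-4-(3,4,5-trimethoxyphenyl)but-2-ynoate
Product: 5 methyl (R,E)-4-hydroxy-4-(3,4,5-trimethoxyphenyl)but-2-enoate
Conditions: NaAlH2(OCH2CH2OMe)2 (1.5 equiv), THF, −72 °C; then aq KNaC4H4O6
Reagents that add atoms: none
Why: Hydroxyl-directed trans-hydroalumination of a gamma-hydroxy ynoate: the alkoxy-bound aluminium hydride delivers hydride to C3 from within, and protonolysis of the vinyl–aluminium bond should give the E alkene only, the ester being inert at this temperature. The carbinol centre is not touched.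

Step 3
Reactants: 6 2-chloro-4-hydroxybenzonitrile
Product: 7 3-chloro-4-cyanophenyl N-(propan-2-yl)carbamate
Conditions: i-PrNCO, Et3N (cat.), CH2Cl2, rt
Reagents that add atoms: isopropyl isocyanate, CC(C)N=C=O
Why: Amine-catalysed addition of a phenol to an isocyanate (carbamoylation); the N–H carbamate is a strong ortho-directing group that can later be removed with mild base.

Step 4
Reactants: 7 3-chloro-4-cyanophenyl N-(propan-2-yl)carbamate
Product: 10 3-chloro-4-cyano-2-(trimethylsilyl)phenyl N-(propan-2-yl)carbamate, via N-silyl carbamate 8 (not isolated), via N-silyl C-silyl carbamate 9 (not isolated)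
Conditions: TMSOTf, TMEDA, THF, 0 °C → rt; then TMSCl (3 equiv), LiTMP (2.5 equiv), −78 °C; aq NaHSO4
Reagents that add atoms: chlorotrimethylsilane, C[Si](C)(C)Cl
Why: Directed ortho-metalation with in situ silyl quench: N-silylation (8) masks the acidic N–H, and the hindered amide LiTMP, which unlike an alkyllithium should not add to the nitrile, removes the proton flanked by the carbamate oxygen and chlorine. TMSCl already present traps the aryllithium at −78 °C before loss of LiCl or anionic Fries rearrangement can set in, and the N–Si bond of 9 is hydrolysed on work-up.

Step 5
Reactants: 10 3-chloro-4-cyano-2-(trimethylsilyl)phenyl N-(propan-2-yl)carbamate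
Product: 12 3-chloro-4-cyano-2-(trimethylsilyl)phenyl trifluoromethanesulfonate, via 2-silylphenol 11 (not isolated)
Conditions: DBU, Et2NH, MeCN, 40 °C; then PhNTf2, rt
Reagents that add atoms: N-phenylbis(trifluoromethanesulfonimide), O=S(=O)(N(c1ccccc1)S(=O)(=O)C(F)(F)F)C(F)(F)F
Why: Base-induced elimination of the N–H carbamate (E1cB) expels isopropyl isocyanate, which Et2NH scavenges as a urea, and the phenoxide of 11 is sulfonylated in the same flask by the mild triflating agent PhNTf2. The electron-poor phenoxide is a good leaving group in the first stage and the C–Si bond is not exposed to acid.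

Step 6
Reactants: 5 methyl (R,E)-4-hydroxy-4-(3,4,5-trimethoxyphenyl)but-2-enoate; 12 3-chloro-4-cyano-2-(trimethylsilyl)phenyl trifluoromethanesulfonate
Product: 16 methyl 2-[(2R,3R)-4-chloro-5-cyano-2-(3,4,5-trimethoxyphenyl)-2,3-dihydro-1-benzofuran-3-yl]acetate, via sodium alkoxide 13 (not isolated), via aryne 14 (not isolated), via sodium ester enolate 15 (not isolated)
Conditions: NaH (1.0 equiv to 5), THF, 0 °C; then CsF, 18-crown-6, slow addition of 12 (0.7 equiv), −20 °C → rt; aq NH4Cl
Reagents that add atoms: none
Why: Proposed new method: fluoride attacks silicon of 12 and triflate leaves, so that aryne 14 is released slowly into an excess of preformed alkoxide 13, whose oxygen adds to the aryne carbon remote from chlorine (the future C7a) and forms O1–C7a. The carbanion thus placed at C3a, next to chlorine, adds to the enoate beta-carbon to form C3–C3a, and ester enolate 15 is protonated at the quench. The closest known reaction type is the fluoride-induced aryne annulation in which a heteroatom nucleophile adds to the aryne and the aryl anion then closes a ring by intramolecular Michael addition (xanthenes from 2-hydroxychalcones); an aliphatic alkoxide carrying its own acceptor has not been used in this way. The dihydrofuran ring closes in the 5-exo-trig mode. The new stereocentre C3 is controlled by the carbinol centre C2 inside the forming ring: the enoate terminus should swing to the face opposite the C2 aryl group and give the 2,3-trans (2R,3R) isomer, while C2 keeps its configuration because its C–O bond is not broken. Regioselectivity on the aryne is required and is secured by the inductive chlorine at C4, which distorts the triple bond and stabilises charge at C3a, with the nitrile para to C7a acting in the same direction. Chemoselectivity is required as well: with no O–H left after deprotonation and a five-membered transition state, ring closure should outrun protonation and chloride loss from the carbanion, and the E geometry of 5 keeps the alkoxide from lactonising.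

Step 7
Reactants: 16 methyl 2-[(2R,3R)-4-chloro-5-cyano-2-(3,4,5-trimethoxyphenyl)-2,3-dihydro-1-benzofuran-3-yl]acetate
Product: 17 methyl 2-[(2R,3R)-5-cyano-2-(3,4,5-trimethoxyphenyl)-2,3-dihydro-1-benzofuran-3-yl]acetate
Conditions: Pd(OAc)2 (5 mol%), XPhos (10 mol%), HCO2Na (3 equiv), DMF, 90 °C
Reagents that add atoms: none
Why: Palladium-catalysed transfer hydrodechlorination: zerovalent palladium with the bulky biarylphosphine inserts into the hindered C4–Cl bond, which the ortho nitrile activates, formate replaces chloride and loses CO2, and reductive elimination forms C4–H. Under these homogeneous, hydrogen-gas-free conditions the nitrile, the ester and the benzylic C2–O1 bond should be untouched.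

Step 8
Reactants: 17 methyl 2-[(2R,3R)-5-cyano-2-(3,4,5-trimethoxyphenyl)-2,3-dihydro-1-benzofuran-3-yl]acetate
Product: 18 2-[(2R,3R)-5-cyano-2-(3,4,5-trimethoxyphenyl)-2,3-dihydro-1-benzofuran-3-yl]acetic acid
Conditions: LiOH, THF/H2O, 0 °C → rt; then 1 M HCl to pH 3
Reagents that add atoms: lithium hydroxide, [Li+].[OH-]
Why: Saponification of a methyl ester under conditions too mild to hydrate an aryl nitrile; C3 is beta to the carbonyl and carries no leaving group, so neither epimerisation nor ring opening is expected.

Step 9
Reactants: 18 2-[(2R,3R)-5-cyano-2-(3,4,5-trimethoxyphenyl)-2,3-dihydro-1-benzofuran-3-yl]acetic acid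
Product: 21 (2R,3S)-3-(hydroxymethyl)-2-(3,4,5-trimethoxyphenyl)-2,3-dihydro-1-benzofuran-5-carbonitrile, via thiohydroxamate ester 19 (not isolated), via hydroperoxide 20 (not isolated)
Conditions: 1-hydroxypyridine-2(1H)-thione, DCC, DMAP (cat.), CH2Cl2, dark, rt; then t-BuSH, O2, PhMe, visible light, 10 °C; then PPh3
Reagents that add atoms: dioxygen, O=O
Why: Barton decarboxylation with oxygen trapping: photolysis of 19 gives the primary radical on the C3 arm, which is captured by O2, and the peroxyl radical takes hydrogen from t-BuSH to give 20 while the thiyl radical carries the chain. PPh3 then reduces the hydroperoxide to the alcohol, and C3 itself is not involved.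

Step 10
Reactants: 21 (2R,3S)-3-(hydroxymethyl)-2-(3,4,5-trimethoxyphenyl)-2,3-dihydro-1-benzofuran-5-carbonitrile
Product: 23 (2R,3S)-3-(hydroxymethyl)-2-(3,4,5-trimethoxyphenyl)-2,3-dihydro-1-benzofuran-5-carbaldehyde, via aldimine 22 (not isolated)
Conditions: i-Bu2AlH (3 equiv), CH2Cl2, −78 → −40 °C; then 10% aq citric acid, 0 °C
Reagents that add atoms: water, O
Why: Partial reduction of an aryl nitrile with i-Bu2AlH stops at the aluminium-bound aldimine, which gives the aldehyde on mild acid hydrolysis of 22. The first hydride equivalent is consumed by the hydroxyl group, which is thereby masked as its aluminium alkoxide.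

Step 11
Reactants: 23 (2R,3S)-3-(hydroxymethyl)-2-(3,4,5-trimethoxyphenyl)-2,3-dihydro-1-benzofuran-5-carbaldehyde; 24 methyl (triphenylphosphoranylidene)acetate
Product: 25 methyl (E)-3-[(2R,3S)-3-(hydroxymethyl)-2-(3,4,5-trimethoxyphenyl)-2,3-dihydro-1-benzofuran-5-yl]prop-2-enoate
Conditions: PhMe, 60 °C
Reagents that add atoms: none
Why: Wittig olefination with a stabilised ylide, which is E-selective and tolerates the free hydroxyl group; no base is present that could affect C2 or C3.

Step 12
Reactants: 25 methyl (E)-3-[(2R,3S)-3-(hydroxymethyl)-2-(3,4,5-trimethoxyphenyl)-2,3-dihydro-1-benzofuran-5-yl]prop-2-enoate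
Product: 26 (E)-3-[(2R,3S)-3-(hydroxymethyl)-2-(3,4,5-trimethoxyphenyl)-2,3-dihydro-1-benzofuran-5-yl]prop-2-en-1-ol
Conditions: i-Bu2AlH (4 equiv), CH2Cl2, −78 °C; then aq KNaC4H4O6
Reagents that add atoms: none
Why: 1,2-Reduction of an alpha,beta-unsaturated ester with i-Bu2AlH at low temperature gives the allylic alcohol and leaves the alkene alone. The neutral tartrate work-up avoids acid, to which the cinnamyl alcohol and the benzylic ether are sensitive.

## Compound list

1 | 3,4,5-trimethoxybenzaldehyde | COc1cc(C=O)cc(OC)c1OC | starting material
2 | methyl propiolate | C#CC(=O)OC | starting material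
3 | methyl 3-(methylzincio)prop-2-ynoate | C[Zn]C#CC(=O)OC | intermediate
4 | methyl (S)-4-hydroxy-4-(3,4,5-trimethoxyphenyl)but-2-ynoate | COc1cc([C@H](O)C#CC(=O)OC)cc(OC)c1OC | intermediate
5 | methyl (R,E)-4-hydroxy-4-(3,4,5-trimethoxyphenyl)but-2-enoate | COc1cc([C@H](O)/C=C/C(=O)OC)cc(OC)c1OC | intermediate
6 | 2-chloro-4-hydroxybenzonitrile | N#Cc1ccc(O)cc1Cl | starting material
7 | 3-chloro-4-cyanophenyl N-(propan-2-yl)carbamate | CC(C)NC(=O)Oc1ccc(C#N)c(Cl)c1 | intermediate
8 | 3-chloro-4-cyanophenyl N-(propan-2-yl)-N-(trimethylsilyl)carbamate | CC(C)N([Si](C)(C)C)C(=O)Oc1ccc(C#N)c(Cl)c1 | intermediate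
9 | 3-chloro-4-cyano-2-(trimethylsilyl)phenyl N-(propan-2-yl)-N-(trimethylsilyl)carbamate | CC(C)N([Si](C)(C)C)C(=O)Oc1ccc(C#N)c(Cl)c1[Si](C)(C)C | intermediate
10 | 3-chloro-4-cyano-2-(trimethylsilyl)phenyl N-(propan-2-yl)carbamate | CC(C)NC(=O)Oc1ccc(C#N)c(Cl)c1[Si](C)(C)C | intermediate
11 | 2-chloro-4-hydroxy-3-(trimethylsilyl)benzonitrile | C[Si](C)(C)c1c(O)ccc(C#N)c1Cl | intermediate
12 | 3-chloro-4-cyano-2-(trimethylsilyl)phenyl trifluoromethanesulfonate | C[Si](C)(C)c1c(Cl)c(C#N)ccc1OS(=O)(=O)C(F)(F)F | intermediate
13 | sodium (1R,2E)-4-methoxy-4-oxo-1-(3,4,5-trimethoxyphenyl)but-2-en-1-olate | COc1cc([C@H]([O-])/C=C/C(=O)OC)cc(OC)c1OC.[Na+] | intermediate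
14 | 2-chloro-3,4-didehydrobenzonitrile (3-chloro-4-cyanobenzyne) | N#CC1=C(Cl)C#CC=C1 | intermediate
15 | sodium enolate of 16 (ester enolate on the C3 arm, 2R,3R) | COc1cc([C@@H]2Oc3ccc(C#N)c(Cl)c3[C@H]2C=C([O-])OC)cc(OC)c1OC.[Na+] | intermediate
16 | methyl 2-[(2R,3R)-4-chloro-5-cyano-2-(3,4,5-trimethoxyphenyl)-2,3-dihydro-1-benzofuran-3-yl]acetate | COc1cc([C@@H]2Oc3ccc(C#N)c(Cl)c3[C@H]2CC(=O)OC)cc(OC)c1OC | intermediate
17 | methyl 2-[(2R,3R)-5-cyano-2-(3,4,5-trimethoxyphenyl)-2,3-dihydro-1-benzofuran-3-yl]acetate | COc1cc([C@@H]2Oc3ccc(C#N)cc3[C@H]2CC(=O)OC)cc(OC)c1OC | intermediate
18 | 2-[(2R,3R)-5-cyano-2-(3,4,5-trimethoxyphenyl)-2,3-dihydro-1-benzofuran-3-yl]acetic acid | COc1cc([C@@H]2Oc3ccc(C#N)cc3[C@H]2CC(=O)O)cc(OC)c1OC | intermediate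
19 | 2-thioxopyridin-1(2H)-yl 2-[(2R,3R)-5-cyano-2-(3,4,5-trimethoxyphenyl)-2,3-dihydro-1-benzofuran-3-yl]acetate | COc1cc([C@@H]2Oc3ccc(C#N)cc3[C@H]2CC(=O)On4ccccc4=S)cc(OC)c1OC | intermediate
20 | (2R,3S)-3-(hydroperoxymethyl)-2-(3,4,5-trimethoxyphenyl)-2,3-dihydro-1-benzofuran-5-carbonitrile | COc1cc([C@@H]2Oc3ccc(C#N)cc3[C@H]2COO)cc(OC)c1OC | intermediate
21 | (2R,3S)-3-(hydroxymethyl)-2-(3,4,5-trimethoxyphenyl)-2,3-dihydro-1-benzofuran-5-carbonitrile | COc1cc([C@@H]2Oc3ccc(C#N)cc3[C@H]2CO)cc(OC)c1OC | intermediate
22 | [(2R,3S)-5-(iminomethyl)-2-(3,4,5-trimethoxyphenyl)-2,3-dihydro-1-benzofuran-3-yl]methanol | COc1cc([C@@H]2Oc3ccc(C=N)cc3[C@H]2CO)cc(OC)c1OC | intermediate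
23 | (2R,3S)-3-(hydroxymethyl)-2-(3,4,5-trimethoxyphenyl)-2,3-dihydro-1-benzofuran-5-carbaldehyde | COc1cc([C@@H]2Oc3ccc(C=O)cc3[C@H]2CO)cc(OC)c1OC | intermediate
24 | methyl (triphenylphosphoranylidene)acetate | COC(=O)C=P(c1ccccc1)(c1ccccc1)c1ccccc1 | starting material
25 | methyl (E)-3-[(2R,3S)-3-(hydroxymethyl)-2-(3,4,5-trimethoxyphenyl)-2,3-dihydro-1-benzofuran-5-yl]prop-2-enoate | COc1cc([C@@H]2Oc3ccc(/C=C/C(=O)OC)cc3[C@H]2CO)cc(OC)c1OC | intermediate
26 | (E)-3-[(2R,3S)-3-(hydroxymethyl)-2-(3,4,5-trimethoxyphenyl)-2,3-dihydro-1-benzofuran-5-yl]prop-2-en-1-ol | COc1cc([C@@H]2Oc3ccc(/C=C/CO)cc3[C@H]2CO)cc(OC)c1OC | target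

## Step count and least certain steps

Total step count: 12. Longest linear sequence: 10 steps (steps 3 to 12, from 6); the branch from 1 and 2 has 2 steps before it joins at step 6.

**Step 6 (bears the label).**
- What may go wrong: the carbanion at C3a may be lost before it closes the ring, by protonation from adventitious or substrate-derived acids or by expulsion of the neighbouring chloride. Alkoxide 13 may also be consumed by its own base-induced processes: a 1,3-hydrogen shift at the doubly activated carbinol, intermolecular oxa-Michael addition, or attack at the sulfonyl sulfur of 12. The cause is that a free alkoxide and a very reactive aryl anion coexist with several electrophiles. Incomplete facial control in the closure would in addition erode the trans selectivity.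
- Fallback (known chemistry): it sets out from 5, through alkoxide 13, and returns at 17, so that step 7 falls away. Nucleophilic aromatic substitution of 13 on 3-bromo-4-fluorobenzonitrile F1 (NaH, THF/DMF, 0 °C) displaces the fluoride para to the nitrile without touching the carbinol C–O bond and should give methyl (R,E)-4-(2-bromo-4-cyanophenoxy)-4-(3,4,5-trimethoxyphenyl)but-2-enoate F2. Tin hydride-mediated aryl radical cyclisation of F2 (Bu3SnH, AIBN, PhH, 80 °C, slow addition) is a 5-exo-trig closure onto the enoate beta-carbon; it forms C3–C3a and should give 17 with the same trans preference. Bromine fixes the site of C–C bond formation, so no chlorine is needed.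

**Step 4.**
- What may go wrong: the amide base or the aryllithium may attack the nitrile, the ortho-chloro aryllithium may eliminate LiCl, or the carbamoyl group may migrate (anionic Fries rearrangement). Each becomes competitive if silylation of the anion is not faster than these processes at −78 °C.
- Fallback: it sets out from 6 and returns at 11, which is then triflated to 12 as in the second half of step 5. O-Silylation of 6 (HN(SiMe3)2, neat, 80 °C) gives 2-chloro-4-[(trimethylsilyl)oxy]benzonitrile F3. LiTMP in THF at −78 °C removes the same proton between oxygen and chlorine, and the aryllithium is quenched at once within the molecule by a 1,3 oxygen-to-carbon silyl shift (retro-Brook rearrangement) to the lithium salt of 11. No carbamate and no external silyl electrophile are needed, and the lifetime of the aryl anion is minimal.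

**Step 9.**
- What may go wrong: the primary radical may fragment by cleavage of the C2–C3 bond, which would produce a benzylic, oxygen-stabilised radical, or it may abstract hydrogen from the thiol before it meets oxygen, which amounts to reductive decarboxylation. Both gain ground because dissolved oxygen is dilute.
- Fallback: it sets out from 17 and returns at 21, replacing steps 8 and 9 by ionic chemistry. Enolate hydroxylation (KN(SiMe3)2, THF, −78 °C; 2-(phenylsulfonyl)-3-phenyloxaziridine) gives methyl 2-[(2R,3S)-5-cyano-2-(3,4,5-trimethoxyphenyl)-2,3-dihydro-1-benzofuran-3-yl]-2-hydroxyacetate F4 as a mixture at the new carbinol. LiBH4 (THF, 0 °C) reduces the ester to (2R,3S)-3-(1,2-dihydroxyethyl)-2-(3,4,5-trimethoxyphenyl)-2,3-dihydro-1-benzofuran-5-carbonitrile F5. Glycol cleavage with NaIO4 (THF/H2O) gives (2R,3R)-3-formyl-2-(3,4,5-trimethoxyphenyl)-2,3-dihydro-1-benzofuran-5-carbonitrile F6, which is reduced in the same flask with NaBH4 to 21. Any epimerisation of the aldehyde would converge on the more stable trans isomer.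

**Step 7.**
- What may go wrong: oxidative addition at the doubly ortho-substituted C–Cl bond may be slow, so that at the higher temperature then needed hydride-driven side reactions (partial reduction of the nitrile, cleavage of the benzylic C2–O1 bond) catch up.
- Fallback: it sets out from 16 and returns at 17 by a radical-anion pathway in place of metal insertion. Single-electron reduction of the chloro nitrile arene by a photoexcited organic reductant (10-phenylphenothiazine, Bu3N, HCO2H, MeCN, 390 nm) is followed by loss of chloride from the radical anion and hydrogen-atom transfer to the aryl radical. This fallback makes no new compound (entry F0).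

## Further compounds

F1 | step 6 | 3-bromo-4-fluorobenzonitrile | N#Cc1ccc(F)c(Br)c1
F2 | step 6 | methyl (R,E)-4-(2-bromo-4-cyanophenoxy)-4-(3,4,5-trimethoxyphenyl)but-2-enoate | COc1cc([C@H](Oc2ccc(C#N)cc2Br)/C=C/C(=O)OC)cc(OC)c1OC
F3 | step 4 | 2-chloro-4-[(trimethylsilyl)oxy]benzonitrile | C[Si](C)(C)Oc1ccc(C#N)c(Cl)c1
F4 | step 9 | methyl 2-[(2R,3S)-5-cyano-2-(3,4,5-trimethoxyphenyl)-2,3-dihydro-1-benzofuran-3-yl]-2-hydroxyacetate (both epimers at the carbinol) | COc1cc([C@@H]2Oc3ccc(C#N)cc3[C@H]2C(O)C(=O)OC)cc(OC)c1OC
F5 | step 9 | (2R,3S)-3-(1,2-dihydroxyethyl)-2-(3,4,5-trimethoxyphenyl)-2,3-dihydro-1-benzofuran-5-carbonitrile (both epimers at the carbinol) | COc1cc([C@@H]2Oc3ccc(C#N)cc3[C@H]2C(O)CO)cc(OC)c1OC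
F6 | step 9 | (2R,3R)-3-formyl-2-(3,4,5-trimethoxyphenyl)-2,3-dihydro-1-benzofuran-5-carbonitrile | COc1cc([C@@H]2Oc3ccc(C#N)cc3[C@H]2C=O)cc(OC)c1OC
F0 | step 7 | none | none
A1 | alternative 1 | (2R,3S)-3-{[tert-butyl(dimethyl)silyl]oxymethyl}-2-(3,4,5-trimethoxyphenyl)-2,3-dihydrobenzofuran fused at C4 (Si) and C5 (CH2) to a 1,1-diisopropyl-1,3-dihydro-2,1-benzoxasilole | COc1cc([C@@H]2Oc3ccc4CO[Si](C(C)C)(C(C)C)c4c3[C@H]2CO[Si](C)(C)C(C)(C)C)cc(OC)c1OC
A2 | alternative 1 | triyne: (1R,2S)-1-(ethynyloxy)-1-(3,4,5-trimethoxyphenyl)-2-{[tert-butyl(dimethyl)silyl]oxymethyl}but-3-yne carrying Si(i-Pr)2–O–CH2–C≡CH on the alkyne terminus | COc1cc([C@H](OC#C)[C@H](CO[Si](C)(C)C(C)(C)C)C#C[Si](C(C)C)(C(C)C)OCC#C)cc(OC)c1OC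
A3 | alternative 2 | methyl (2R,3R)-5-bromo-2-(3,4,5-trimethoxyphenyl)-2,3-dihydro-1-benzofuran-3-carboxylate | COc1cc([C@@H]2Oc3ccc(Br)cc3[C@H]2C(=O)OC)cc(OC)c1OC
A4 | alternative 2 | (2R)-6-bromo-2-(3,4,5-trimethoxyphenyl)-2,3-dihydro-4H-chromen-4-one | COc1cc([C@H]2CC(=O)c3cc(Br)ccc3O2)cc(OC)c1OC
A5 | alternative 3 | [(2R,3S)-5-bromo-2-(3,4,5-trimethoxyphenyl)-2,3-dihydro-1-benzofuran-3-yl]methanol | COc1cc([C@@H]2Oc3ccc(Br)cc3[C@H]2CO)cc(OC)c1OC
A6 | alternative 3 | (2S)-2-(5-bromo-2-hydroxyphenyl)-1-(3,4,5-trimethoxyphenyl)propane-1,3-diol (either configuration at C1) | COc1cc(C(O)[C@H](CO)c2cc(Br)ccc2O)cc(OC)c1OC
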